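Percentage points of the solid substrate charged are the unit of the readings below, and each reading scatters by 2 percentage points. In a closed, stirred flask a suspended solid substrate gives target and isomer of the product; the noon run is the flask asked about.

| flask | solid substrate | remark | time |
|---|---|---|---|
| noon | 0.20 M | the very flask that is asked about, followed so far |  |
| autumn | 0.10 M | run made earlier |  |
| flask | 0.20 M |  | 1.5 h |

- noon (time / min: isomer of the product / %, target / %): 5.00: 1, 14; 10.0: 0, 42; 15.0: 1, 69; 20.0: 4, 88; 25.0: 0, 92
- autumn (time / min: isomer of the product / %, target / %): 12.0: 1, 83; 25.0: 1, 96; 40.0: 0, 98; 50.0: 2, 99; 60.0: 0, 96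

(standard deviation of a reading: 2 percentage points)

- at the start none of the solid substrate is in solution
- a reading or a percentage of target counts all its forms, free or not

- share of isomer of the product in isomer of the product plus target at 2.0 min
- share of isomer of the product in isomer of the product plus target at 1.5 h
- which of isomer of the product and target there is more of at 1.5 h

Read down the columns. The noon target climbs to 92% at 25.0 min, and the autumn target reads 96% at 25.0 min and 96% at 60.0 min, so it shows no net fall between those two autumn rows. The isomer column has no trend: its largest entry, 4% at 20.0 min in the noon run, is followed by 0%.

Single isomer readings say little, so the rows of both runs are summed. The pooled isomer share w, the isomer column's sum divided by the sum of both columns (a selectivity), is 1.27%. The scatter of a sum grows with the root of the row count, so w carries about 0.8 points. The part left as target is 98.7%, far above w, so this reckoning puts target ahead. No row stands as early as 2.0 min or as late as 1.5 h, so w is carried to both times without a reading of its own.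

The forecast, from the same rows, gives 1.3% at 2.0 min, 1.3% at 1.5 h and target in the lead, holding that "target is not visibly isomerising".

The flask gives 2.03% at 2.0 min and 2.08% at 1.5 h, with target ahead, 97.3% against 2.06%.

    starting material → intermediate (k = 0.00380 s⁻¹)
    intermediate ⇌ target (K = 13.0, k = 0.0160 s⁻¹)
    intermediate ⇌ isomer of the product (K = 47.0, k = 3.20 × 10⁻⁴ s⁻¹)
    solid substrate ⇌ starting material, rate k4*(cs4 - [starting material]) while solid is left; crystals form when [starting material] > cs4 (solubility = 0.0640 M, k = 0.0110 s⁻¹)
    starting material → decomposition product (k = 2.00 × 10⁻⁵ s⁻¹)
    crystals ⇌ target, rate k6*(cs6 - [target]) while solid is left; crystals form when [target] > cs6 (solubility = 2.40 mM, k = 0.100 s⁻¹)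

The neighbour flask holds 0.050 M of solid substrate, all else unchanged. Reckoned with w, its end products, 99.1% of the charge, contain isomer of the product to 1.26% of the charge, and target leads. The neighbour flask ends with 96.6% target and 2.51% isomer of the product, so target leads there too. The share of isomer of the product in the neighbour flask is 2.03% at 2.0 min and 2.53% at 1.5 h.

Readings and results were computed for substances that don't exist; noise was put on by code.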